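## Retrosynthetic overview

1. The target is lutein plus one oxygen. The only bond to make is C4–O, cis to the C3 oxygen. All 40 carbons, the all-E polyene and the centres C3, C3' and C6' come with lutein.
2. Triol ⇐ hydride cleavage of both carbonates in a cis-fused 3,4-cyclic carbonate that also carries a 3'-O-Boc group.
3. Cyclic carbonate ⇐ key C4–O disconnection: oxidative ionisation of C4–H in lutein bis(tert-butyl carbonate), with the C4 cation captured by the carbonyl oxygen of the C3 carbonate.
4. Bis(tert-butyl carbonate) ⇐ lutein + Boc2O.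
5. Ring order: the β and ε rings are present from the start. The only ring formed is a temporary 1,3-dioxolan-2-one (step 2), which is opened again in step 3.

**Assumption:** crystalline (all-E,3R,3'R,6'R)-lutein from marigold, sold in bulk as a food-supplement ingredient, counts as a cheap commercial starting material; one recrystallisation to remove the few per cent of zeaxanthin is not counted as a step.

**Handling:** all operations run under argon, in dim light, in base-washed glassware and with peroxide-free solvents.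

**Descriptor note:** C3 is R in 1 and 2 and S in 5 and 6. This is only because C4 outranks C2 once it bears oxygen; the C3–O bond is never broken.

## Route

Step 1
Reactants: 1 lutein = (all-E,3R,3'R,6'R)-β,ε-carotene-3,3'-diol
Product: 2 lutein bis(tert-butyl carbonate) = (all-E,3R,3'R,6'R)-3,3'-bis(tert-butoxycarbonyloxy)-β,ε-carotene
Conditions: Boc2O (4 equiv), DMAP (0.3 equiv), THF, 0 °C to rt, 6 h
Reagents that add atoms: di-tert-butyl dicarbonate (Boc2O), CC(C)(C)OC(=O)OC(=O)OC(C)(C)C
Why: DMAP-catalysed O-tert-butoxycarbonylation (nucleophilic-catalysis acylation) of both secondary alcohols runs under neutral conditions and touches no C–O bond and no part of the polyene, so 3R, 3'R and 6'R carry over unchanged and no new stereocentre is formed.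

Step 2
Reactants: 2 lutein bis(tert-butyl carbonate)
Product: 5 cis-fused cyclic carbonate = (all-E,3S,4R,3'R,6'R)-3'-(tert-butoxycarbonyloxy)-β,ε-carotene-3,4-diyl carbonate, via C4 polyenyl cation 3 (not isolated), via tert-butoxydioxolanylium ion 4 (not isolated)
Conditions: NBS (1.0 equiv, slow addition), 2,6-di-tert-butyl-4-methylpyridine (1.5 equiv), 4 Å MS, EtOH-free CH2Cl2 (5 mM), −45 °C to −10 °C until the blue colour has faded to orange; cold aq NaHCO3; deactivated neutral alumina
Reagents that add atoms: none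
Why: Proposed new method: neighbouring-carbonate-directed oxidative C4–H oxygenation of a carotenoid β end group (a C–H variant of the Woodward–Prévost cis-hydroxylation): NBS removes two electrons and one proton from the polyene terminus, as in the known NBS 4-alkoxylation of β,β- and β,ε-carotene, giving the blue cation 3 (charge spread from C4 to C7'); the only nucleophile held next to it is the carbonyl oxygen of the C3 O-Boc group, which can reach C4 alone and only along the axial trajectory on the face carrying the C3 oxygen, so closure to 4 makes the C4–O bond and sets 4R cis to C3–O by geometry; immediate loss of the tert-butyl cation (isobutene plus a proton taken by the hindered pyridine, which is too bulky to add to 3 and slow to deprotonate it) makes the capture irreversible although 3 is strongly stabilised; the ε ring is spared because C3'–H is deactivated by its carbonate, the isolated C4'=C5' bond is far less electron-rich than the decaene, and C6'–H lies near the nodal plane of the polyene; closest known reaction types are NBS C4 functionalisation of carotenes by external nucleophiles, tert-butyl carbonate capture of halonium ions (iodocarbonate cyclisation) and oxidative C–H cleavage with tethered nucleophiles.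

Step 3
Reactants: 5 cis-fused cyclic carbonate
Product: 6 (all-E,3S,4R,3'R,6'R)-β,ε-carotene-3,4,3'-triol (target)
Conditions: LiAlH4 (3 equiv), THF, −20 °C to 0 °C, 30 min; Na2SO4·10H2O; crystallisation from CH2Cl2/hexane (gives the all-E isomer)
Reagents that add atoms: none
Why: LiAlH4 reduction of carbonates (the classical hydride cleavage of carotenol esters) attacks only the two carbonyl carbons, so all three C–O bonds and all four stereocentres are kept, the polyene is inert, and no acid that could re-ionise C4–O or C3'–O is ever present.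

## Compound list

1 | lutein, (all-E,3R,3'R,6'R)-β,ε-carotene-3,3'-diol | CC1=C[C@H](O)CC(C)(C)[C@H]1/C=C/C(C)=C/C=C/C(C)=C/C=C/C=C(C)/C=C/C=C(C)/C=C/C1=C(C)C[C@@H](O)CC1(C)C | starting material

2 | lutein bis(tert-butyl carbonate), (all-E,3R,3'R,6'R)-3,3'-bis(tert-butoxycarbonyloxy)-β,ε-carotene | CC1=C[C@H](OC(=O)OC(C)(C)C)CC(C)(C)[C@H]1/C=C/C(C)=C/C=C/C(C)=C/C=C/C=C(C)/C=C/C=C(C)/C=C/C1=C(C)C[C@@H](OC(=O)OC(C)(C)C)CC1(C)C | intermediate

3 | C4 polyenyl cation of 2 (drawn in its C4-localised form, charge delocalised to C7') | CC1=C[C@H](OC(=O)OC(C)(C)C)CC(C)(C)[C@H]1/C=C/C(C)=C/C=C/C(C)=C/C=C/C=C(C)/C=C/C=C(C)/C=C/C1=C(C)[CH+][C@@H](OC(=O)OC(C)(C)C)CC1(C)C | intermediate (not isolated)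

4 | cis-fused 2-tert-butoxy-1,3-dioxolan-2-ylium ion on C3/C4 | CC1=C[C@H](OC(=O)OC(C)(C)C)CC(C)(C)[C@H]1/C=C/C(C)=C/C=C/C(C)=C/C=C/C=C(C)/C=C/C=C(C)/C=C/C1=C(C)[C@H]2OC(OC(C)(C)C)=[O+][C@H]2CC1(C)C | intermediate (not isolated)

5 | (all-E,3S,4R,3'R,6'R)-3'-(tert-butoxycarbonyloxy)-β,ε-carotene-3,4-diyl carbonate (cis-fused 1,3-dioxolan-2-one) | CC1=C[C@H](OC(=O)OC(C)(C)C)CC(C)(C)[C@H]1/C=C/C(C)=C/C=C/C(C)=C/C=C/C=C(C)/C=C/C=C(C)/C=C/C1=C(C)[C@H]2OC(=O)O[C@H]2CC1(C)C | intermediate

6 | (all-E,3S,4R,3'R,6'R)-β,ε-carotene-3,4,3'-triol | CC1=C[C@H](O)CC(C)(C)[C@H]1/C=C/C(C)=C/C=C/C(C)=C/C=C/C=C(C)/C=C/C=C(C)/C=C/C1=C(C)[C@@H](O)[C@@H](O)CC1(C)C | target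

## Step count and risks

Total step count: 3. Longest linear sequence: 3.

Expected yields: step 1 about 85–90 %, step 2 about 35–50 % based on recovered 2, step 3 about 80 %.

**Most likely to fail, first: step 2 (the proposed new step).**

- Risks:
  - The carbonate oxygen may close too slowly onto a very stabilised cation.
  - Cation 3 may lose H6' or a methyl proton to give retro-type polyenes.
  - Product 5 may be over-oxidised.
  - The cation may scramble E/Z geometry.
- Fallback (known chemistry only): it sets out from 2 and comes back at 5. The C4 centre is then set by hydride delivery to a ketone instead of by C–O closure.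
  - The C4 methylene of 2 is taken to the ketone by the known hypobromous-acid allylic oxidation of β end groups (NaBrO3/NaHSO3, CHCl3/H2O, 0–5 °C). This reaction type converts zeaxanthin into astaxanthin. It gives (all-E,3S,3'R,6'R)-3,3'-bis(tert-butoxycarbonyloxy)-β,ε-caroten-4-one F1.
  - NaBH4 (THF/EtOH, 0 °C) gives the cis alcohol (all-E,3S,4R,3'R,6'R)-3,3'-bis(tert-butoxycarbonyloxy)-β,ε-caroten-4-ol F2. It forms beside the trans epimer (all-E,3S,4S,3'R,6'R)-3,3'-bis(tert-butoxycarbonyloxy)-β,ε-caroten-4-ol F3.
  - DBU (CH2Cl2, 0 °C) closes the cis hydroxy carbonate onto its neighbouring Boc group to give 5. The trans epimer closes much more slowly and is removed by chromatography.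
  - Cost: two more steps and a poorly selective reduction.

**Second: step 3.**

- Risks: aluminium Lewis acidity or hydride could ionise or hydrogenolyse the polyene-allylic C4–O bond or the allylic C3'–O bond.
- Fallback: it sets out from 5 and comes back at 6. Cleavage is by base solvolysis, without hydride or Lewis acid.
  - K2CO3 in MeOH/THF at rt opens the strained cyclic carbonate. This gives (all-E,3S,4R,3'R,6'R)-3'-(tert-butoxycarbonyloxy)-β,ε-carotene-3,4-diol F4.
  - Standard hot carotenoid saponification (10 % KOH in MeOH, THF, 50 °C) then hydrolyses the hindered 3'-O-Boc group to give 6.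

**Third: step 1.**

- Risks: DMAP/Boc2O can give symmetrical carbonates that link two lutein units, or incomplete reaction at one hydroxyl.
- Fallback: it sets out from 1 and comes back at 2. The order of bond formation is reversed, so the alcohol is activated first and the tert-butoxy group is added last.
  - 1,1'-Carbonyldiimidazole (CH2Cl2, rt) gives lutein 3,3'-bis(1H-imidazole-1-carboxylate) F5.
  - LiOtBu (THF, −20 °C) converts this into 2.

## Further compounds

F1 | step 2 | (all-E,3S,3'R,6'R)-3,3'-bis(tert-butoxycarbonyloxy)-β,ε-caroten-4-one | CC1=C[C@H](OC(=O)OC(C)(C)C)CC(C)(C)[C@H]1/C=C/C(C)=C/C=C/C(C)=C/C=C/C=C(C)/C=C/C=C(C)/C=C/C1=C(C)C(=O)[C@@H](OC(=O)OC(C)(C)C)CC1(C)C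
F2 | step 2 | (all-E,3S,4R,3'R,6'R)-3,3'-bis(tert-butoxycarbonyloxy)-β,ε-caroten-4-ol | CC1=C[C@H](OC(=O)OC(C)(C)C)CC(C)(C)[C@H]1/C=C/C(C)=C/C=C/C(C)=C/C=C/C=C(C)/C=C/C=C(C)/C=C/C1=C(C)[C@@H](O)[C@@H](OC(=O)OC(C)(C)C)CC1(C)C
F3 | step 2 | (all-E,3S,4S,3'R,6'R)-3,3'-bis(tert-butoxycarbonyloxy)-β,ε-caroten-4-ol | CC1=C[C@H](OC(=O)OC(C)(C)C)CC(C)(C)[C@H]1/C=C/C(C)=C/C=C/C(C)=C/C=C/C=C(C)/C=C/C=C(C)/C=C/C1=C(C)[C@H](O)[C@@H](OC(=O)OC(C)(C)C)CC1(C)C
F4 | step 3 | (all-E,3S,4R,3'R,6'R)-3'-(tert-butoxycarbonyloxy)-β,ε-carotene-3,4-diol | CC1=C[C@H](OC(=O)OC(C)(C)C)CC(C)(C)[C@H]1/C=C/C(C)=C/C=C/C(C)=C/C=C/C=C(C)/C=C/C=C(C)/C=C/C1=C(C)[C@@H](O)[C@@H](O)CC1(C)C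
F5 | step 1 | lutein 3,3'-bis(1H-imidazole-1-carboxylate) | CC1=C[C@H](OC(=O)n2ccnc2)CC(C)(C)[C@H]1/C=C/C(C)=C/C=C/C(C)=C/C=C/C=C(C)/C=C/C=C(C)/C=C/C1=C(C)C[C@@H](OC(=O)n2ccnc2)CC1(C)C
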